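**Retrosynthetic overview**
- The dihydropyranone (the only ring) is disconnected last, at O1–C6 and C2–C3, to (15Z)-tetracos-15-enal and a 4-methoxy-2-silyloxypenta-1,3-diene; a catalytic asymmetric aldol/cyclocondensation sets C2.
- The C24 aldehyde comes from the TBS ether of (15Z)-tetracos-15-en-1-ol, which is assembled in one operation from three components: n-octyllithium (as its Gilman cuprate), acetylene and TBSO(CH2)14I.
- In that operation the octyl CH2–vinyl CH bond (C15′–C16′ of the side chain) forms by syn-carbocupration and the C13′–C14′ bond by alkylation of the resulting (Z)-alkenylcuprate.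
- Enabling feature: the isolated cis-CH=CH unit C14′=C15′, two sp2 CH atoms between two unbranched CH2 chains and 13 CH2 groups away from the ring, is the exact retron of acetylene as a two-carbon linchpin.
- Ring order: no ring forms in the key step; the six-membered O-heterocycle (O1–C2–C3–C4(=O)–C5=C6) closes in the final step.

Key step: step 4

Remark: the sense of induction in step 9 is assumed to follow that of (S)-BINOL–Ti(IV)-catalysed allylation and Mukaiyama aldol additions (nucleophile to the Si face of the aldehyde), which for an unbranched alkyl aldehyde corresponds to the (R)-product.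

**Step 1**
Reactants: 1 tetradecane-1,14-diol
Product: 2 14-{[tert-butyl(dimethyl)silyl]oxy}tetradecan-1-ol
Conditions: NaH (1.0 equiv), THF, 40 °C; then TBSCl (1.0 equiv), rt
Reagents that add atoms: tert-butyldimethylsilyl chloride, CC(C)(C)[Si](C)(C)Cl
Why: O-silylation of the mono-sodium alkoxide formed with one equivalent of base should favour the mono-TBS ether, with diol and bis-ether separable by chromatography.

**Step 2**
Reactants: 2 14-{[tert-butyl(dimethyl)silyl]oxy}tetradecan-1-ol
Product: 3 tert-butyl[(14-iodotetradecyl)oxy]dimethylsilane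
Conditions: PPh3, I2, imidazole, CH2Cl2, 0 °C → rt
Reagents that add atoms: iodine, II
Why: Appel-type iodination, in which iodide displaces the alkoxyphosphonium group at the primary carbon by SN2 while the imidazole buffer keeps the TBS ether intact.

**Step 3**
Reactants: 4 1-bromooctane
Product: 5 n-octyllithium (titrated stock solution in Et2O)
Conditions: Li (1% Na, 2.2 equiv), Et2O, −15 → 0 °C; filtered and titrated
Reagents that add atoms: lithium metal, [Li]
Why: Reductive lithiation of a primary alkyl bromide in ether is the classical preparation of primary alkyllithiums, and the low temperature limits Wurtz coupling.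

**Step 4**
Reactants: 5 n-octyllithium, 6 acetylene, 3 tert-butyl[(14-iodotetradecyl)oxy]dimethylsilane
Product: 9 tert-butyldimethyl{[(15Z)-tetracos-15-en-1-yl]oxy}silane, via lithium dioctylcuprate 7 (not isolated), via lithium bis[(Z)-dec-1-enyl]cuprate 8 (not isolated)
Conditions: CuBr·SMe2 (0.5 equiv per 5), Et2O, −40 °C; HC≡CH (1 equiv per 5), −50 → −25 °C; then 3 (limiting), THF, HMPA, P(OEt)3, −40 → 20 °C; aq NH4Cl/NH3
Reagents that add atoms: none
Why: Two equivalents of 5 and CuBr·SMe2 give the Gilman cuprate 7, whose two C(sp3)–Cu bonds add syn across acetylene (Normant-type carbocupration), forming the octyl CH2–vinyl CH bond (C15′–C16′) and the cis-alkenyl–copper bond of 8 in the same event; 8 then alkylates iodide 3 with retention at the sp2 carbon (oxidative addition/reductive elimination at copper), forming C13′–C14′. The closest known reaction type is the carbocupration of acetylene by lithium dialkylcuprates followed by alkylation of the (Z)-dialkenylcuprate with a primary alkyl iodide in THF/HMPA/P(OEt)3, as used for long-chain Z-alkene pheromones of the same chain pattern. No ring is closed and no stereocentre is created; the Z geometry is controlled by the syn addition and by the configurational stability of the alkenylcuprate at these temperatures. The step needs mono-insertion of acetylene, secured by keeping the carbocupration at or below −25 °C, since a second insertion to a dienylcuprate sets in only when warmer. It also needs full conversion of 7 before 3 is added, secured by a slight excess of acetylene, so that no direct octyl–alkyl coupling occurs. Only one alkenyl group of 8 is transferred, so 8 is used in excess over 3, and the TBS ether is inert to the cuprate.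

**Step 5**
Reactants: 9 tert-butyldimethyl{[(15Z)-tetracos-15-en-1-yl]oxy}silane
Product: 10 (15Z)-tetracos-15-en-1-ol
Conditions: TBAF, THF, rt
Reagents that add atoms: none
Why: Fluoride-mediated desilylation is driven by Si–F bond formation and leaves the isolated Z-alkene untouched.

**Step 6**
Reactants: 10 (15Z)-tetracos-15-en-1-ol
Product: 11 (15Z)-tetracos-15-enal
Conditions: TEMPO (cat.), PhI(OAc)2, CH2Cl2, rt
Reagents that add atoms: none
Why: TEMPO/PhI(OAc)2 oxidation (oxoammonium-mediated) should stop at the aldehyde under anhydrous conditions and does not isomerise the Z-alkene.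

**Step 7**
Reactants: 12 pentane-2,4-dione (acetylacetone)
Product: 13 (3E)-4-methoxypent-3-en-2-one
Conditions: HC(OMe)3, MeOH, TsOH (cat.), rt → 50 °C; distillation
Reagents that add atoms: trimethyl orthoformate, COC(OC)OC
Why: Acid-catalysed enol-ether formation (ketalisation by the orthoester, then loss of methanol) of the 1,3-diketone should give the conjugated, thermodynamically preferred (E)-β-methoxy enone.

**Step 8**
Reactants: 13 (3E)-4-methoxypent-3-en-2-one
Product: 14 (3E)-4-methoxy-2-[(trimethylsilyl)oxy]penta-1,3-diene
Conditions: LDA, THF, −78 °C; TMSCl, −78 °C → rt; non-aqueous work-up, distillation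
Reagents that add atoms: chlorotrimethylsilane, C[Si](C)(C)Cl
Why: Kinetic α′-deprotonation of the methyl ketone and O-silylation of the cross-conjugated enolate (silyl enol ether formation) should give the 2-silyloxy diene with the (E)-enol ether geometry retained.

**Step 9**
Reactants: 11 (15Z)-tetracos-15-enal, 14 (3E)-4-methoxy-2-[(trimethylsilyl)oxy]penta-1,3-diene
Product: 16 (2R)-6-methyl-2-[(14Z)-tricos-14-en-1-yl]-2,3-dihydro-4H-pyran-4-one, via silyl aldol adduct 15 (not isolated)
Conditions: (S)-BINOL (20 mol %), Ti(OiPr)4 (10 mol %), 4 Å MS, Et2O, −20 °C; then TFA, CH2Cl2, 0 °C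
Reagents that add atoms: none
Why: In this Ti(IV)–BINOL-catalysed Mukaiyama aldol/cyclocondensation (formal hetero-Diels–Alder reaction) the (S)-BINOL–Ti complex should direct C1 of the diene to the Si face of the aldehyde, setting C2 as R (O > CH2C=O > alkyl chain), after which TFA closes the ring by 6-endo-trig attack of the C2 oxygen on the β-methoxy enone with loss of methanol and the silyl group, leaving the stereocentre untouched.

**Compound list**
1 | tetradecane-1,14-diol | OCCCCCCCCCCCCCCO | starting material
2 | 14-{[tert-butyl(dimethyl)silyl]oxy}tetradecan-1-ol | OCCCCCCCCCCCCCCO[Si](C)(C)C(C)(C)C | intermediate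
3 | tert-butyl[(14-iodotetradecyl)oxy]dimethylsilane | ICCCCCCCCCCCCCCO[Si](C)(C)C(C)(C)C | intermediate
4 | 1-bromooctane | CCCCCCCCBr | starting material
5 | n-octyllithium (Et2O solution) | [Li]CCCCCCCC | intermediate
6 | acetylene | C#C | starting material
7 | lithium dioctylcuprate | [Li+].CCCCCCCC[Cu-]CCCCCCCC | intermediate
8 | lithium bis[(Z)-dec-1-enyl]cuprate | [Li+].CCCCCCCC/C=C\[Cu-]/C=C\CCCCCCCC | intermediate
9 | tert-butyldimethyl{[(15Z)-tetracos-15-en-1-yl]oxy}silane | CCCCCCCC/C=C\CCCCCCCCCCCCCCO[Si](C)(C)C(C)(C)C | intermediate
10 | (15Z)-tetracos-15-en-1-ol | CCCCCCCC/C=C\CCCCCCCCCCCCCCO | intermediate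
11 | (15Z)-tetracos-15-enal | CCCCCCCC/C=C\CCCCCCCCCCCCCC=O | intermediate
12 | pentane-2,4-dione | CC(=O)CC(C)=O | starting material
13 | (3E)-4-methoxypent-3-en-2-one | CO/C(C)=C/C(C)=O | intermediate
14 | (3E)-4-methoxy-2-[(trimethylsilyl)oxy]penta-1,3-diene | CO/C(C)=C/C(=C)O[Si](C)(C)C | intermediate
15 | (2E,6R,20Z)-2-methoxy-6-[(trimethylsilyl)oxy]nonacosa-2,20-dien-4-one | CCCCCCCC/C=C\CCCCCCCCCCCCC[C@@H](O[Si](C)(C)C)CC(=O)/C=C(\C)OC | intermediate
16 | (2R)-6-methyl-2-[(14Z)-tricos-14-en-1-yl]-2,3-dihydro-4H-pyran-4-one | CCCCCCCC/C=C\CCCCCCCCCCCCC[C@@H]1CC(=O)C=C(C)O1 | target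

**Step count**
Total: 9 steps. Longest linear sequence: 6 steps (1 → 2 → 3 → 9 → 10 → 11 → 16, i.e. steps 1, 2, 4, 5, 6, 9).

**Steps most likely to fail**

Step 4. A second acetylene may insert into the alkenyl–copper bond if the temperature rises, carbocupration may stay incomplete so that octyl–copper species are alkylated directly, and transfer of the alkenyl group to the long-chain iodide may be sluggish. The fallback sets out from 3 and returns at 9. Displacement of the iodide of 3 with lithium acetylide–ethylenediamine complex in DMSO would give tert-butyl(hexadec-15-yn-1-yloxy)dimethylsilane F1. Deprotonation with n-BuLi and alkylation with 1-bromooctane 4 in THF/DMPU would give tert-butyldimethyl(tetracos-15-yn-1-yloxy)silane F2, making the same octyl–carbon bond at the alkyne oxidation level. Lindlar semihydrogenation (Pd/CaCO3/Pb, quinoline, H2) would then give 9.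

Step 9. Facial discrimination (sense as well as magnitude) may be insufficient for an unbranched long-chain aldehyde, and turnover with the 1-methyl-substituted diene may be slow enough for an unselective background aldol to compete. The fallback sets out from 11 and returns at 16. Roskamp homologation of 11 (ethyl diazoacetate, cat. SnCl2) would give ethyl (17Z)-3-oxohexacos-17-enoate F3. Noyori asymmetric hydrogenation with a Ru–(R)-BINAP catalyst at low hydrogen pressure, conditions that spare isolated disubstituted alkenes, would give ethyl (3R,17Z)-3-hydroxyhexacos-17-enoate F4. Aminolysis with MeNHOMe·HCl/iPrMgCl would give the Weinreb amide (3R,17Z)-3-hydroxy-N-methoxy-N-methylhexacos-17-enamide F5. Addition of excess 1-propynylmagnesium bromide would give (6R,20Z)-6-hydroxynonacos-20-en-2-yn-4-one F6. Gold(I)-catalysed 6-endo-dig oxa-Michael cyclisation would then give 16.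

Step 1. Statistical over-silylation to the bis-ether and incomplete conversion caused by the low solubility of the C14 diol may erode the supply of 2. The fallback sets out from 1 and returns at 3. Monobromination with 48% HBr in refluxing toluene, where extraction of the bromo alcohol into the organic phase suppresses the second substitution, would give 14-bromotetradecan-1-ol F7. Silylation (TBSCl, imidazole, CH2Cl2) would give [(14-bromotetradecyl)oxy](tert-butyl)dimethylsilane F8. Finkelstein exchange (NaI, acetone, reflux) would give 3.

**Further compounds**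
F1 | step 4 | tert-butyl(hexadec-15-yn-1-yloxy)dimethylsilane | C#CCCCCCCCCCCCCCCO[Si](C)(C)C(C)(C)C
F2 | step 4 | tert-butyldimethyl(tetracos-15-yn-1-yloxy)silane | CCCCCCCCC#CCCCCCCCCCCCCCCO[Si](C)(C)C(C)(C)C
F3 | step 9 | ethyl (17Z)-3-oxohexacos-17-enoate | CCCCCCCC/C=C\CCCCCCCCCCCCCC(=O)CC(=O)OCC
F4 | step 9 | ethyl (3R,17Z)-3-hydroxyhexacos-17-enoate | CCCCCCCC/C=C\CCCCCCCCCCCCC[C@@H](O)CC(=O)OCC
F5 | step 9 | (3R,17Z)-3-hydroxy-N-methoxy-N-methylhexacos-17-enamide | CCCCCCCC/C=C\CCCCCCCCCCCCC[C@@H](O)CC(=O)N(C)OC
F6 | step 9 | (6R,20Z)-6-hydroxynonacos-20-en-2-yn-4-one | CCCCCCCC/C=C\CCCCCCCCCCCCC[C@@H](O)CC(=O)C#CC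
F7 | step 1 | 14-bromotetradecan-1-ol | OCCCCCCCCCCCCCCBr
F8 | step 1 | [(14-bromotetradecyl)oxy](tert-butyl)dimethylsilane | BrCCCCCCCCCCCCCCO[Si](C)(C)C(C)(C)C
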